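The readings are calculated for an exercise; scatter was added.

I started at the late end of the earlier runs, where X was still climbing.

all flasks: D 0.13 mM
- north-east: J 0.10 M; E 0.60 M; Z 4 mM; temperature 20 °C; run made earlier
- north-west: J 0.15 M; E 0.60 M; Z 4 mM; temperature 45 °C; run made earlier
- west: J 0.20 M; E 0.60 M; Z 8 mM; temperature 20 °C; run made earlier
- green: J 0.20 M; E 0.600 M; Z 4.0 mM; at 65 °C throughout; time 1.0 d
- ochre: J 0.20 M; E 0.600 M; Z 4.0 mM; at 25 °C until 15 h, from then on at 65 °C; time 3.0 d

north-east run (percent of the J charged): time / d: X / % = 0.417: 0.4; 0.833: 0; 1.25: 0.7; 1.67: 0.8; 2.00: 1.8; 2.50: 2.1; 3.00: 3.1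

north-west run (percent of the J charged): time / h: X / % = 4.00: 0.3; 8.00: 1.2; 12.0: 3.5; 15.0: 3.1; 20.0: 5.7; 25.0: 7.3

west run (percent of the J charged): time / d: X / % = 0.250: 0.3; 0.833: 0.7; 1.25: 2.0; 2.00: 3.0; 3.00: 6.8

(each reading ± 0.5 percentage points)

- which one finishes higher in amount of X, in percent of the J charged ("neither" within 2 percentage points) (green / ochre / neither)
- amount of X at the end, in percent of the J charged, green
- amount of X at the end, in percent of the J charged, ochre

The north-west run at 45 °C looked wrong at first. From 8.00 h to 25.0 h the time grew 3.12-fold, yet the reading of X grew 6.08-fold, although J and E do not grow. I read this as a lag: X comes through an unseen intermediate that must fill first.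

Then I froze c_E, c_Z and c_D. In green and ochre, c_E starts at 3.00 times c_J, so with one E per J it does not fall below 66.7% of its charge. I took c_Z and c_D as constant, since Z and D are catalysts. Each of two stages in a row is then pseudo-first-order. The early readings show the product of the two rates, so I gave both one rate r. With x the sum of r over time, the fraction of J arrived as X is 1 − (1 + x)e^(−x), which for small x inverts to x ≈ √(2X) + 2X/3.

I took the percent as free of c_J, as an assumption of mine, since the west run changed c_J and c_Z together. The last readings gave x = 0.270 in the north-east run and 0.431 in the north-west run, so r was 0.00375 h⁻¹ at 20 °C and 0.0172 h⁻¹ at 45 °C. That reads as an apparent activation energy of 47.3 kJ mol⁻¹. The stage rate, the common first-order rate of the two stages taken as equal, then came out in my reckoning at 0.0497 h⁻¹ at 65 °C and 0.00519 h⁻¹ at 25 °C.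

For green I reckoned x = 1.19, so X = 33.4%. For ochre I reckoned x = 2.91, so X = 78.7%.

The forecast said ochre, with 32% for green and 75% for ochre, reading that “there is a lag from an intermediate or slow activation”.

Green gave 38.8% and ochre 78.4%, so ochre finished higher.

    J + Z → Z + G (k = 1.59 M⁻¹ h⁻¹, Ea = 52.0 kJ mol⁻¹)
    E + D + G → D + X (k = 64.7 M⁻² h⁻¹, Ea = 47.0 kJ mol⁻¹)
    X ⇌ L (K = 1.43, k = 0.00723 h⁻¹, Ea = 112 kJ mol⁻¹, ΔH = −90.0 kJ mol⁻¹)
    (constants at 25 °C)

At the end of green, the intermediate G held 44.4% of the J charged. By the stage rate 0.0497 h⁻¹, I reckoned ochre's hold of 15 h at 25 °C as worth 1.57 h at 65 °C, and at the change ochre held 0.329% X.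

For a repeat of green at 80 °C, I reckoned the stage rate at 0.102 h⁻¹, so x = 2.44 and X = 70.0%. The computed flask gave 73.5%.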